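**Retrosynthetic overview**

- The strategy rests on ring A (C4a, C5, C6, C7, C8, C8a): oxygen sits on the alternate carbons C5, C7 and C8a, and C4a carries the acyl carbon C4, whose chain continues through C3 to C2 and the C19 tail. This is the oxygen pattern of a linear pentaketide with an icosanoyl starter.
- The chromone is therefore disconnected at O1–C2 and C4a–C5 to its isomer 4-hydroxy-6-(2-oxotricos-3-yn-1-yl)-2H-pyran-2-one. Its lactone masks C5 to C8a, and its alkyne holds C2/C3 at the chromone oxidation level.
- C4–C4a is disconnected to the dianion of triacetic acid lactone and a Weinreb ynamide; C3–C4 to a lithium acetylide and a carbamoyl chloride; the C2≡C3 alkyne comes from icosanal by one-carbon homologation.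
- Ring order: the 2-pyranone ring is bought and opened in the last step; there benzene ring A closes first (Claisen) and the 4-pyranone ring second, in one operation.

Key step: step 5

Remark on the chemistry: polycarbonyl intermediates are drawn as metal-free keto tautomers and the β-methoxyenones as E isomers; neither tautomer nor enol-ether geometry affects the outcome, because that carbon ends up as C2 of the pyranone ring.

**Step 1**
Reactants: 1 icosan-1-ol
Product: 2 icosanal
Conditions: TEMPO (10 mol%), PhI(OAc)2 (1.1 equiv), CH2Cl2, rt
Reagents that add atoms: none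
Why: TEMPO-catalysed (oxoammonium) oxidation of a primary alcohol with PhI(OAc)2 as terminal oxidant should stop at the aldehyde in anhydrous CH2Cl2, which also keeps the waxy C20 substrate dissolved.

**Step 2**
Reactants: 2 icosanal; 3 dimethyl (1-diazo-2-oxopropyl)phosphonate
Product: 4 henicos-1-yne
Conditions: K2CO3 (2 equiv), 3 (1.3 equiv), MeOH/THF, 0 °C to rt
Reagents that add atoms: dimethyl (1-diazo-2-oxopropyl)phosphonate (compound 3), COP(=O)(OC)C(=[N+]=[N-])C(C)=O
Why: Seyferth–Gilbert homologation in its Ohira–Bestmann form, mild enough for an enolizable aldehyde, should turn the aldehyde carbon into the internal alkyne carbon (later C2) and deliver the terminal carbon (later C3) from 3.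

**Step 3**
Reactants: 4 henicos-1-yne; 5 N-methoxy-N-methylcarbamoyl chloride
Product: 7 N-methoxy-N-methyldocos-2-ynamide, via lithium henicos-1-yn-1-ide 6 (not isolated)
Conditions: n-BuLi (1.05 equiv), THF, −40 to 0 °C; then cannulated into 5 (1.3 equiv), THF, −78 °C to rt
Reagents that add atoms: N-methoxy-N-methylcarbamoyl chloride (compound 5), CON(C)C(Cl)=O
Why: Nucleophilic acyl substitution of a carbamoyl chloride by a lithium acetylide should install the future C4 carbonyl, and inverse addition to excess of the much more electrophilic chloride should suppress a second acetylide addition to the product amide.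

**Step 4**
Reactants: 7 N-methoxy-N-methyldocos-2-ynamide; 8 triacetic acid lactone (4-hydroxy-6-methyl-2H-pyran-2-one)
Product: 11 4-hydroxy-6-(2-oxotricos-3-yn-1-yl)-2H-pyran-2-one, via triacetic acid lactone dilithium dianion 9 (not isolated), via dilithium tetrahedral adduct 10 (not isolated)
Conditions: 8 (1.3 equiv), LiN(i-Pr)2 (2.7 equiv), THF, −78 to −20 °C; then 7 (1.0 equiv), −78 to −40 °C; poured into cold 1 M HCl
Reagents that add atoms: none
Why: C-acylation of the lactone dianion at its most basic (6-methyl) carbon by a Weinreb amide is a known polyketide chain extension, and the lithium-chelated adduct 10 should persist until the acid quench, which secures 1,2-addition, a single addition and protection of the ynone from amine conjugate addition.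

**Step 5**
Reactants: 11 4-hydroxy-6-(2-oxotricos-3-yn-1-yl)-2H-pyran-2-one
Product: 14 5,7-dihydroxy-2-nonadecylchromone, via methyl (E)-9-methoxy-3,5,7-trioxooctacos-8-enoate 12 (not isolated), via (E)-3-methoxy-1-(2,4,6-trihydroxyphenyl)docos-2-en-1-one 13 (not isolated)
Conditions: Mg(OMe)2 (6 equiv), MeOH/THF, reflux; then HCl/MeOH to pH 1, 50 °C, same flask
Reagents that add atoms: none
Why: Proposed new method: methoxide should open the lactone of 11 at its carbonyl and add across the triple bond (in either order) to give the magnesium-chelated trioxo ester 12, whose C6 methylene (the former 6-CH2 of the pyranone, flanked by the C5 and C7 carbonyls) attacks the ester carbonyl in a 6-exo-trig Claisen closure that forms the C4a–C5 bond and, after loss of methoxide and enolization, phloroglucinol ring A of 13. One of the two equivalent ortho phenols of 13 then attacks the methoxy-bearing β-carbon (6-endo-trig addition followed by elimination of methanol, completed in the acid stage), forming the O1–C2 bond and the 4-pyranone ring, so that the step is a net isomerization. The closest known reactions are the Mg(OMe)2-mediated opening and Claisen recyclization of 6-(2-oxoalkyl)-4-hydroxy-2-pyranones to 2-acylphloroglucinols and the acid cyclization of ortho-hydroxyaryl β-alkoxyenones to chromones; running both on an alkynyl ketone in one flask has not been demonstrated. No stereocenter is formed, and the new double bonds are endocyclic. The step needs Claisen closure and not aldol closure of C2 onto the C7 ketone: the terminus is kept as a methyl ester inside a magnesium chelate, C7 is deactivated as a vinylogous ester and C8 cannot enolize, while the symmetry of the phloroglucinol allows only one chromone.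

**Compound list**

1 | icosan-1-ol | CCCCCCCCCCCCCCCCCCCCO | starting material
2 | icosanal | CCCCCCCCCCCCCCCCCCCC=O | intermediate
3 | dimethyl (1-diazo-2-oxopropyl)phosphonate (Ohira–Bestmann reagent) | COP(=O)(OC)C(=[N+]=[N-])C(C)=O | starting material
4 | henicos-1-yne | CCCCCCCCCCCCCCCCCCCC#C | intermediate
5 | N-methoxy-N-methylcarbamoyl chloride | CON(C)C(Cl)=O | starting material
6 | lithium henicos-1-yn-1-ide (not isolated) | CCCCCCCCCCCCCCCCCCCC#C[Li] | intermediate
7 | N-methoxy-N-methyldocos-2-ynamide | CCCCCCCCCCCCCCCCCCCC#CC(=O)N(C)OC | intermediate
8 | triacetic acid lactone (4-hydroxy-6-methyl-2H-pyran-2-one) | Cc1cc(O)cc(=O)o1 | starting material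
9 | dilithium dianion of triacetic acid lactone, lithium 6-(lithiomethyl)-2-oxo-2H-pyran-4-olate (not isolated) | [Li]Cc1cc(O[Li])cc(=O)o1 | intermediate
10 | dilithium tetrahedral adduct, lithium 6-[2-(lithiooxy)-2-(methoxy(methyl)amino)tricos-3-yn-1-yl]-2-oxo-2H-pyran-4-olate, racemic (not isolated) | CCCCCCCCCCCCCCCCCCCC#CC(O[Li])(Cc1cc(O[Li])cc(=O)o1)N(C)OC | intermediate
11 | 4-hydroxy-6-(2-oxotricos-3-yn-1-yl)-2H-pyran-2-one | CCCCCCCCCCCCCCCCCCCC#CC(=O)Cc1cc(O)cc(=O)o1 | intermediate
12 | methyl (E)-9-methoxy-3,5,7-trioxooctacos-8-enoate, present as its magnesium chelate (not isolated) | CCCCCCCCCCCCCCCCCCC/C(OC)=C\C(=O)CC(=O)CC(=O)CC(=O)OC | intermediate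
13 | (E)-3-methoxy-1-(2,4,6-trihydroxyphenyl)docos-2-en-1-one (not isolated) | CCCCCCCCCCCCCCCCCCC/C(OC)=C\C(=O)c1c(O)cc(O)cc1O | intermediate
14 | 5,7-dihydroxy-2-nonadecylchromone | CCCCCCCCCCCCCCCCCCCc1cc(=O)c2c(O)cc(O)cc2o1 | target

**Total step count:** 5
**Longest linear sequence:** 5 steps (1 → 2 → 4 → 7 → 11 → 14)

**Steps most likely to fail**

1. Step 5 (proposed new method). The chain may close by aldol instead of Claisen condensation. The chain enolate oxygen may cyclize early onto the triple bond and the resulting monocycle may not reopen. The ester may relactonize on acidification, or the pyranone C5 may add to the alkyne before the lactone opens. The fallback uses known aryl ynone chemistry, sets out from Weinreb ynamide 7 and returns at target 14. Phloroglucinol would be protected with chloromethyl methyl ether and i-Pr2NEt to give 1,3,5-tris(methoxymethoxy)benzene F1. n-BuLi in THF at 0 °C should lithiate F1 between two acetal oxygens to [2,4,6-tris(methoxymethoxy)phenyl]lithium F2. Addition of F2 to 7 at −78 °C and acid quench should give 1-[2,4,6-tris(methoxymethoxy)phenyl]docos-2-yn-1-one F3. Warm HCl in methanol would remove the three acetals to 1-(2,4,6-trihydroxyphenyl)docos-2-yn-1-one F4, whose ortho phenol should close 6-endo-dig onto the acid-activated ynone in the same flask to give 14.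

2. Step 4. The dianion or the amide base may add in conjugate fashion to the ynamide, propargylic deprotonation may isomerize the alkyne, and the poorly soluble dianion may convert incompletely. The fallback replaces acylation by aldol addition and oxidation, sets out from alkyne 4 and returns at 11. Acetylide 6 (n-BuLi, THF) would be formylated with N,N-dimethylformamide and quenched into aqueous KH2PO4 to give docos-2-ynal F5. Dianion 9 should add 1,2 to F5 at −78 °C to give racemic 4-hydroxy-6-(2-hydroxytricos-3-yn-1-yl)-2H-pyran-2-one F6. Oxidation of the propargylic alcohol of F6 with MnO2 in CH2Cl2/THF should give 11.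

3. Step 3. A second acetylide may add to the product amide, and acylation may stall because the long-chain acetylide is poorly soluble at low temperature. The fallback builds the amide from the acid, sets out from alkyne 4 and returns at 7. Acetylide 6 would be carboxylated with CO2 to docos-2-ynoic acid F7. F7 would be activated as the mixed anhydride (isobutyl chloroformate, N-methylmorpholine, −20 °C) and coupled with N,O-dimethylhydroxylamine hydrochloride to give 7.

**Further compounds**

F1 | step 5 | 1,3,5-tris(methoxymethoxy)benzene | COCOc1cc(OCOC)cc(OCOC)c1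
F2 | step 5 | [2,4,6-tris(methoxymethoxy)phenyl]lithium | [Li]c1c(OCOC)cc(OCOC)cc1OCOC
F3 | step 5 | 1-[2,4,6-tris(methoxymethoxy)phenyl]docos-2-yn-1-one | CCCCCCCCCCCCCCCCCCCC#CC(=O)c1c(OCOC)cc(OCOC)cc1OCOC
F4 | step 5 | 1-(2,4,6-trihydroxyphenyl)docos-2-yn-1-one | CCCCCCCCCCCCCCCCCCCC#CC(=O)c1c(O)cc(O)cc1O
F5 | step 4 | docos-2-ynal | CCCCCCCCCCCCCCCCCCCC#CC=O
F6 | step 4 | 4-hydroxy-6-(2-hydroxytricos-3-yn-1-yl)-2H-pyran-2-one (racemic) | CCCCCCCCCCCCCCCCCCCC#CC(O)Cc1cc(O)cc(=O)o1
F7 | step 3 | docos-2-ynoic acid | CCCCCCCCCCCCCCCCCCCC#CC(=O)O
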